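**Plan**

- Retrosynthesis: the O–CH3 bond of the vinylogous ester is cut first (back to the 2-hydroxy-1,4-naphthoquinone), then the quinone ring is opened at C2=C3 and C1–C8a in one stroke.
- Enabling feature: the quinone ring carries oxygen on C1, C2 and C4 while C3 is a CH. C1–C2 is therefore an oxalyl unit (a 1,2-dielectrophile) and C8a–C4a–C4–C3 is an ortho-metalated aryl methyl ketone enolate (a 1,4-C,C-dinucleophile). An iodine on C8a, the benzo-ring carbon between the acyl-bearing C4a and the aryl-bearing C8, decides which ortho carbon reacts.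
- The iodide goes back to an amine (Sandmeyer), the biaryl bond C8–C1' to a Suzuki coupling, the bromide to an amine-directed bromination, and the acetyl group to an ortho-acylation of 3,4-dimethylaniline.
- Forward: the benzo ring is bought; acetyl, bromine, trimethoxyphenyl and iodine are set around it in that order, the quinone ring is annulated in one operation, and O-methylation ends the route.
- Stereochemistry: the target has no stereocentre, so none is set.

Key step: step 5

Remark: the SMILES defines no configuration for the hindered biaryl axis, so the axis is left undefined (a racemate if rotation should be slow).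

**Route**

Step 1
Reactants: 1 3,4-dimethylaniline; 2 acetonitrile
Product: 4 1-(2-amino-4,5-dimethylphenyl)ethan-1-one, via ketimine 3 (not isolated)
Conditions: BCl3, AlCl3, MeCN, 1,2-dichloroethane, 0 °C → reflux; then 2 M HCl, 80 °C
Reagents that add atoms: water (O)
Why: Sugasawa ortho-acylation: the aniline–BCl3 adduct delivers the AlCl3-activated nitrile to an ortho carbon through a six-membered boron chelate, the ortho position not flanked by the 3-methyl group reacts, and acid hydrolysis of the chelated ketimine 3 frees the ketone.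

Step 2
Reactants: 4 1-(2-amino-4,5-dimethylphenyl)ethan-1-one
Product: 5 1-(2-amino-3-bromo-4,5-dimethylphenyl)ethan-1-one
Conditions: NBS (1.0 equiv), MeCN, 0 °C → rt
Reagents that add atoms: N-bromosuccinimide (O=C1CCC(=O)N1Br)
Why: Electrophilic aromatic bromination directed by the amino group: its para position carries a methyl group and its other ortho position the acetyl group, so only C3 is open, while C6 is deactivated by the ortho acetyl group.

Step 3
Reactants: 5 1-(2-amino-3-bromo-4,5-dimethylphenyl)ethan-1-one; 6 (2,4,5-trimethoxyphenyl)boronic acid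
Product: 7 1-[2-amino-4,5-dimethyl-3-(2,4,5-trimethoxyphenyl)phenyl]ethan-1-one
Conditions: Pd(OAc)2, SPhos, K3PO4, toluene/H2O, 100 °C
Reagents that add atoms: none
Why: Suzuki–Miyaura coupling; Pd(OAc)2 with the bulky biaryl phosphine SPhos is established for di-ortho-substituted aryl bromides and ortho-substituted boronic acids and tolerates the free amine and the ketone.

Step 4
Reactants: 7 1-[2-amino-4,5-dimethyl-3-(2,4,5-trimethoxyphenyl)phenyl]ethan-1-one
Product: 9 1-[2-iodo-4,5-dimethyl-3-(2,4,5-trimethoxyphenyl)phenyl]ethan-1-one, via diazonium salt 8 (not isolated)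
Conditions: NaNO2, aq. H2SO4/MeCN, 0 °C; urea; then KI, 0 °C → rt
Reagents that add atoms: potassium iodide ([K+].[I-])
Why: Diazotisation and iododediazoniation (Sandmeyer-type, no copper needed): iodide reduces the diazonium ion to the aryl radical, which should be trapped by iodine faster than it can attack the neighbouring ring, and the iodide is added at 0 °C straight after diazotisation so that the diazonium ion does not linger.

Step 5
Reactants: 9 1-[2-iodo-4,5-dimethyl-3-(2,4,5-trimethoxyphenyl)phenyl]ethan-1-one; 10 dimethyl oxalate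
Product: 14 2-hydroxy-6,7-dimethyl-8-(2,4,5-trimethoxyphenyl)naphthalene-1,4-dione, via potassium enolate 11 (not isolated), via lithiated enolate 12 (not isolated), via glyoxylate enolate 13 (not isolated)
Conditions: KH, THF, 0 °C; t-BuLi (2.1 equiv), −78 °C; (CO2Me)2 (1.1 equiv), −78 °C → rt; aq. HCl
Reagents that add atoms: none
Why: KH turns the acetyl group of 9 into potassium enolate 11 (H2 is the only by-product, so no protic amine remains to quench the carbanion), and iodine–lithium exchange with t-BuLi (the second equivalent destroys t-BuI) then gives 12, in which C8a and C3 are the two ends of a 1,4-C,C-dinucleophile. The aryllithium acylates one ester of dimethyl oxalate (C1–C8a; the tetrahedral adduct should survive at −78 °C and so block double addition), and on warming enolate 13 attacks the remaining ester carbon (C2–C3) with loss of methoxide; the 1,2,4-trione so formed is deprotonated at once to the 2-hydroxy-1,4-quinone anion, a thermodynamic sink that makes the sequence irreversible. The closest known reaction type is the cyclization of C,C-dianions (for example 2,2'-dilithiobiaryls) with oxalic acid diesters to ring 1,2-diones, here built from a Parham-type aryllithium acylation and a Claisen (Dieckmann-type) condensation. The only ring closed is the quinone ring, by a 6-(enolexo)-exo-trig attack of the enolate carbon on the ester carbonyl; the competing 5-exo aldol addition to the C1 ketone and O-acylation are reversible under the alkoxide conditions and should drain into the quinone anion. No stereocentre is formed. The step needs site selectivity between the two ortho carbons of the aroyl ring and a fixed placement of the oxygens: the iodine marks C8a (not C5), and because C1 and C2 both come from the oxalate while C3 stays a CH, the free hydroxyl can only sit on C2, next to the carbonyl peri to the aryl group.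

Step 6
Reactants: 14 2-hydroxy-6,7-dimethyl-8-(2,4,5-trimethoxyphenyl)naphthalene-1,4-dione
Product: 15 2-methoxy-6,7-dimethyl-8-(2,4,5-trimethoxyphenyl)naphthalene-1,4-dione
Conditions: MeOH, conc. HCl (cat.), reflux
Reagents that add atoms: methanol (CO)
Why: Acid-catalysed etherification of the vinylogous acid (addition of methanol to C2 and loss of water), as in the standard preparation of 2-methoxy-1,4-naphthoquinone from lawsone; under these equilibrating conditions the para-quinone ether is favoured over the 4-methoxy-1,2-quinone, and the aryl methyl ethers are inert.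

**Compound list**

1 | 3,4-dimethylaniline | Cc1ccc(N)cc1C | starting material
2 | acetonitrile | CC#N | starting material
3 | 1-(2-amino-4,5-dimethylphenyl)ethan-1-imine (held as its boron chelate until hydrolysis) | CC(=N)c1cc(C)c(C)cc1N | intermediate
4 | 1-(2-amino-4,5-dimethylphenyl)ethan-1-one | CC(=O)c1cc(C)c(C)cc1N | intermediate
5 | 1-(2-amino-3-bromo-4,5-dimethylphenyl)ethan-1-one | CC(=O)c1cc(C)c(C)c(Br)c1N | intermediate
6 | (2,4,5-trimethoxyphenyl)boronic acid | COc1cc(OC)c(B(O)O)cc1OC | starting material
7 | 1-[2-amino-4,5-dimethyl-3-(2,4,5-trimethoxyphenyl)phenyl]ethan-1-one | CC(=O)c1cc(C)c(C)c(-c2cc(OC)c(OC)cc2OC)c1N | intermediate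
8 | 2-acetyl-4,5-dimethyl-6-(2,4,5-trimethoxyphenyl)benzenediazonium hydrogen sulfate | CC(=O)c1cc(C)c(C)c(-c2cc(OC)c(OC)cc2OC)c1[N+]#N.OS(=O)(=O)[O-] | intermediate
9 | 1-[2-iodo-4,5-dimethyl-3-(2,4,5-trimethoxyphenyl)phenyl]ethan-1-one | CC(=O)c1cc(C)c(C)c(-c2cc(OC)c(OC)cc2OC)c1I | intermediate
10 | dimethyl oxalate | COC(=O)C(=O)OC | starting material
11 | potassium 1-[2-iodo-4,5-dimethyl-3-(2,4,5-trimethoxyphenyl)phenyl]ethen-1-olate | C=C([O-])c1cc(C)c(C)c(-c2cc(OC)c(OC)cc2OC)c1I.[K+] | intermediate
12 | potassium 1-[2-lithio-4,5-dimethyl-3-(2,4,5-trimethoxyphenyl)phenyl]ethen-1-olate | C=C([O-])c1cc(C)c(C)c(-c2cc(OC)c(OC)cc2OC)c1[Li].[K+] | intermediate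
13 | enolate of methyl 2-[2-acetyl-4,5-dimethyl-6-(2,4,5-trimethoxyphenyl)phenyl]-2-oxoacetate (potassium salt shown) | C=C([O-])c1cc(C)c(C)c(-c2cc(OC)c(OC)cc2OC)c1C(=O)C(=O)OC.[K+] | intermediate
14 | 2-hydroxy-6,7-dimethyl-8-(2,4,5-trimethoxyphenyl)naphthalene-1,4-dione | OC1=CC(=O)c2cc(C)c(C)c(-c3cc(OC)c(OC)cc3OC)c2C1=O | intermediate
15 | 2-methoxy-6,7-dimethyl-8-(2,4,5-trimethoxyphenyl)naphthalene-1,4-dione | COC1=CC(=O)c2cc(C)c(C)c(-c3cc(OC)c(OC)cc3OC)c2C1=O | target

**Step count**

Total steps: 6. Longest linear sequence: 6 steps (from 3,4-dimethylaniline).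

**Steps most likely to fail**

1. Step 5. The aryllithium may be quenched by proton transfer before it meets the oxalate, it may add twice to one oxalate, or the closure may stall at the reversible 5-exo aldol or O-acyl stage. The fallback forms the two bonds one after the other; it sets out from 9 and comes back at 14. Ketone 9 is protected as its ethylene ketal, 2-[2-iodo-4,5-dimethyl-3-(2,4,5-trimethoxyphenyl)phenyl]-2-methyl-1,3-dioxolane F1 (ethylene glycol, TsOH, toluene, Dean–Stark). Iodine–lithium exchange (t-BuLi, THF, −78 °C) gives [2-(2-methyl-1,3-dioxolan-2-yl)-4,5-dimethyl-6-(2,4,5-trimethoxyphenyl)phenyl]lithium F2, which is run into excess dimethyl oxalate 10 to give the isolable keto ester methyl 2-[2-(2-methyl-1,3-dioxolan-2-yl)-4,5-dimethyl-6-(2,4,5-trimethoxyphenyl)phenyl]-2-oxoacetate F3. Aqueous HCl in acetone frees the ketone to give methyl 2-[2-acetyl-4,5-dimethyl-6-(2,4,5-trimethoxyphenyl)phenyl]-2-oxoacetate F4, and NaOMe in MeOH closes the ring by Claisen condensation to 14 after acidification.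

2. Step 4. The diazonium ion may be captured inside the molecule before iodide arrives: by azo coupling with the electron-rich ring, by attack of the 2'-methoxy oxygen with loss of the methyl group, or by cyclization onto the enolised acetyl group. The fallback carries out the diazonium chemistry before the biaryl exists; it sets out from 4 and comes back at 12. Iodination of 4 (NIS, MeCN) gives 1-(2-amino-3-iodo-4,5-dimethylphenyl)ethan-1-one F5. Diazotisation (NaNO2, aq. HBr, 0 °C) gives 2-acetyl-6-iodo-4,5-dimethylbenzenediazonium bromide F6, which CuBr converts into 1-(2-bromo-3-iodo-4,5-dimethylphenyl)ethan-1-one F7. A Suzuki coupling with 6 that is selective for the carbon–iodine bond (Pd(PPh3)4, Na2CO3, DME/H2O, 80 °C) gives 1-[2-bromo-4,5-dimethyl-3-(2,4,5-trimethoxyphenyl)phenyl]ethan-1-one F8. KH gives potassium 1-[2-bromo-4,5-dimethyl-3-(2,4,5-trimethoxyphenyl)phenyl]ethen-1-olate F9, and bromine–lithium exchange with t-BuLi gives 12, from which step 5 continues.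

3. Step 3. Protodeboronation of the electron-rich ortho-methoxy boronic acid may outrun transmetalation at the di-ortho-substituted aryl–palladium species, and the ortho-amino ketone may tie up the catalyst by chelation. The fallback replaces the boron nucleophile by a zinc one; it sets out from 5 and comes back at 7. Commercial 1-bromo-2,4,5-trimethoxybenzene is lithiated (n-BuLi, THF, −78 °C) to (2,4,5-trimethoxyphenyl)lithium F10 and transmetalated with ZnCl2 to (2,4,5-trimethoxyphenyl)zinc chloride F11. A Negishi coupling of F11 with 5 (Pd2(dba)3, XPhos, THF, 60 °C) gives 7; arylzinc halides tolerate the free amine and the ketone.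

**Further compounds**

F1 | step 5 | 2-[2-iodo-4,5-dimethyl-3-(2,4,5-trimethoxyphenyl)phenyl]-2-methyl-1,3-dioxolane | CC1(OCCO1)c2cc(C)c(C)c(-c3cc(OC)c(OC)cc3OC)c2I
F2 | step 5 | [2-(2-methyl-1,3-dioxolan-2-yl)-4,5-dimethyl-6-(2,4,5-trimethoxyphenyl)phenyl]lithium | CC1(OCCO1)c2cc(C)c(C)c(-c3cc(OC)c(OC)cc3OC)c2[Li]
F3 | step 5 | methyl 2-[2-(2-methyl-1,3-dioxolan-2-yl)-4,5-dimethyl-6-(2,4,5-trimethoxyphenyl)phenyl]-2-oxoacetate | CC1(OCCO1)c2cc(C)c(C)c(-c3cc(OC)c(OC)cc3OC)c2C(=O)C(=O)OC
F4 | step 5 | methyl 2-[2-acetyl-4,5-dimethyl-6-(2,4,5-trimethoxyphenyl)phenyl]-2-oxoacetate | CC(=O)c1cc(C)c(C)c(-c2cc(OC)c(OC)cc2OC)c1C(=O)C(=O)OC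
F5 | step 4 | 1-(2-amino-3-iodo-4,5-dimethylphenyl)ethan-1-one | CC(=O)c1cc(C)c(C)c(I)c1N
F6 | step 4 | 2-acetyl-6-iodo-4,5-dimethylbenzenediazonium bromide | CC(=O)c1cc(C)c(C)c(I)c1[N+]#N.[Br-]
F7 | step 4 | 1-(2-bromo-3-iodo-4,5-dimethylphenyl)ethan-1-one | CC(=O)c1cc(C)c(C)c(I)c1Br
F8 | step 4 | 1-[2-bromo-4,5-dimethyl-3-(2,4,5-trimethoxyphenyl)phenyl]ethan-1-one | CC(=O)c1cc(C)c(C)c(-c2cc(OC)c(OC)cc2OC)c1Br
F9 | step 4 | potassium 1-[2-bromo-4,5-dimethyl-3-(2,4,5-trimethoxyphenyl)phenyl]ethen-1-olate | C=C([O-])c1cc(C)c(C)c(-c2cc(OC)c(OC)cc2OC)c1Br.[K+]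
F10 | step 3 | (2,4,5-trimethoxyphenyl)lithium | COc1cc(OC)c([Li])cc1OC
F11 | step 3 | (2,4,5-trimethoxyphenyl)zinc chloride | COc1cc(OC)c([Zn]Cl)cc1OC
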